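The numbers of this flask belong to no real substance; the result is computed.

Reckon this flask through the dissolved L, which J feeds and X uses up.

    L + X → E + Q (k1 = 0.76 L mol⁻¹ h⁻¹)
    X + E ⇌ X.E, settled at all times (K2 = 11000 L mol⁻¹)
    E + D ⇌ E.D (K3 = 1.5 × 10⁵ L mol⁻¹, k3 = 24 L mol⁻¹ h⁻¹)
    J ⇌ L, rate k4*(cs4 - [L]) while solid is left; crystals form when [L] > cs4 (cs4 = 0.064 M, k4 = 0.11 h⁻¹)

J 0.10 M; X 0.250 M; D 0.0500 M; time 12 h

- given per volume of solution although it is solid: J
- at the start none of J is in solution
- L means what is dissolved; the solid is not counted in it
- run time (flask): 12 h

- Q at 12 h, in percent of the J charged
- concentration of L in solution at 3.0 h, in percent of saturation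
- the change that raises the amount of Q at 12 h, in percent of the J charged most ("none" if none brings more than 2 percentage points) (green / teal / grey / ochre / none)
- amount of Q at 12 h, in percent of the J charged, after ochre

- green: doubling the amount of X, all else as stated
- teal: doubling the solubility in step 4, all else as stated
- grey: doubling the amount of D, all else as stated
- ochre: doubling the dissolution coefficient of step 4, all else as stated

Replace the falling X by one mean value, X̄. Let u be the constant of L with X times X̄, a pseudo-first-order constant, let f be the dissolution coefficient and s the solubility. L then climbs with a time constant τ, the inverse of f + u, towards f·s·τ, and Q grows at u times that level after a lag of about τ. E sits on X, since the equilibrium constant of step 2 times X at the start is 2800, so each Q costs two X and the mean X stands one Q below the charge. With X at its charge, Q comes to 0.0386 M. That puts X̄ at 0.211 M and τ at 3.70 h. The plateau of L, the level where dissolving and use balance, is 0.0260 M. So I expect Q at 0.0347 M, which is 34.7% of J, and L at 22.6% of saturation at 3.0 h.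

Now turn the settings one by one. Grey: with X at its charge, E held on X reaches doubled D with a half-life of 794 h, far longer than the 12 h run, so I expect no gain. Green: the rule gives 52.9%. Ochre: it gives 55.7%. Teal: at the same X̄ the plateau doubles and so does Q, to 69.4%, but Q plus L then comes to 0.119 M, above the 0.10 M charged, so that figure overshoots. I still choose teal.

The forecast gave Q at 35% of J, L at 21.9% of saturation, Q at 51.8% after ochre, and teal as the best change: “Teal is best.”

The flask gives Q at 35.0% of J and L at 21.9% of saturation, with gains of 0 percentage points for grey, 16 points for green, 17 points for ochre and 25 points for teal, so teal leads and ochre reaches 51.8%. In the flask, half of the dissolving of J up to the asked time is done by 5.29 h, and half of the reaction of L with X up to that time by 7.09 h. At 12.0 h solid J still stands at 39.3% and L at 0.0257 M, against the reckoned plateau of 0.0260 M, while L, each step taken net, is made 1.20 times faster than it is used. The answer y moves by 5 points at a run time of 10.6 h or 13.4 h.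

For the neighbour charged with 0.42 M of X, taking X̄ as that charge less the 0.0347 M reckoned above, the plateau is 0.0175 M and the rule gives Q at 48.7% of J. That neighbour computes to 47.4%.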